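The naphthazarin nucleus is cut at both aryl–carbonyl bonds, C1–C8a and C4–C4a. Because the quinone ring A and the dihydroxybenzo ring B of a 5,8-dihydroxy-1,4-naphthoquinone interchange by tautomerism, ring B (C4a, C5–C8, C8a) can be p-benzoquinone itself and C1–C4 with their two oxygens a succinic anhydride. The key step is the Diels–Alder reaction of p-benzoquinone with the anhydride-derived 2,5-bis(trimethylsilyloxy)furan that already carries the complete (R)-configured side chain at C3; the oxygen-bridged adduct sheds its bridge and aromatizes straight to unprotected shikonin. The stereocenter comes from commercial ethyl (S)-4-bromo-3-hydroxybutanoate, and a final esterification gives the target.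

Key step: step 8

Remark: the two naphthazarin tautomers (1,4-quinone/5,8-diol and 5,8-quinone/1,4-diol) are one compound, and the target SMILES is one drawing of it. Compounds 7–9 are carried as mixtures of epimers at the succinate carbon, which becomes sp2 in step 7.

Step 1
Reactants: 1 ethyl (3S)-4-bromo-3-hydroxybutanoate
Product: 2 ethyl 2-[(2S)-oxiran-2-yl]acetate (ethyl (S)-3,4-epoxybutanoate)
Conditions: Ag2O, 1,2-dimethoxyethane, reflux, dark
Reagents that add atoms: none
Why: Silver-assisted intramolecular Williamson etherification (3-exo-tet closure of the bromohydrin) works without base and so avoids isomerization of the β,γ-epoxy ester to ethyl 4-hydroxybut-2-enoate; the C3–O bond is never broken, so the (S) center of the starting material is retained.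

Step 2
Reactants: 2 ethyl 2-[(2S)-oxiran-2-yl]acetate; 3 (2-methylprop-1-en-1-yl)magnesium bromide
Product: 4 ethyl (3R)-3-hydroxy-6-methylhept-5-enoate
Conditions: 3 (1.5 equiv), CuI (10 mol %), THF, −40 → −20 °C; then aq. NH4Cl
Reagents that add atoms: none
Why: Copper-catalyzed SN2 opening of the terminal epoxide by the alkenyl Grignard reagent at the unsubstituted carbon is faster at low temperature than ester attack or enolization; the stereocenter is a spectator and is named (R) only because the CIP priorities change.

Step 3
Reactants: 4 ethyl (3R)-3-hydroxy-6-methylhept-5-enoate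
Product: 5 ethyl (3R)-3-[(tert-butyldimethylsilyl)oxy]-6-methylhept-5-enoate
Conditions: TBSCl, imidazole, DMF, rt
Reagents that add atoms: tert-butyldimethylsilyl chloride, CC(C)(C)[Si](C)(C)Cl
Why: Imidazole-promoted O-silylation of a secondary alcohol gives an ether that survives the enolate, hydroxide, anhydride and silyl triflate chemistry that follows; no stereocenter is touched.

Step 4
Reactants: 5 ethyl (3R)-3-[(tert-butyldimethylsilyl)oxy]-6-methylhept-5-enoate; 6 ethyl bromoacetate
Product: 7 diethyl 2-[(1R)-1-[(tert-butyldimethylsilyl)oxy]-4-methylpent-3-en-1-yl]butanedioate (both C2 epimers)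
Conditions: LiN(iPr)2 (LDA, 1.1 equiv), THF, −78 °C; then 6, DMPU, −78 → −40 °C
Reagents that add atoms: none
Why: Ester enolate alkylation (SN2 on the α-bromo ester by the kinetic lithium enolate) runs at −78 °C, where β-elimination of the silyloxy group is slow; the new succinate center forms without control and is irrelevant because it becomes sp2 in step 7, while the (R) carbinol center has no acidic hydrogen and is untouched.

Step 5
Reactants: 7 diethyl 2-[(1R)-1-[(tert-butyldimethylsilyl)oxy]-4-methylpent-3-en-1-yl]butanedioate
Product: 8 2-[(1R)-1-[(tert-butyldimethylsilyl)oxy]-4-methylpent-3-en-1-yl]butanedioic acid (both C2 epimers)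
Conditions: LiOH·H2O, THF/MeOH/H2O, rt → 40 °C; then 1 M HCl, 0 °C, to pH 3
Reagents that add atoms: lithium hydroxide, [Li+].[OH-]
Why: Saponification (acyl–oxygen cleavage by hydroxide) of both ethyl esters leaves the silyl ether and the alkene intact, and any epimerization at the succinate carbon does not matter.

Step 6
Reactants: 8 2-[(1R)-1-[(tert-butyldimethylsilyl)oxy]-4-methylpent-3-en-1-yl]butanedioic acid
Product: 9 3-[(1R)-1-[(tert-butyldimethylsilyl)oxy]-4-methylpent-3-en-1-yl]oxolane-2,5-dione (substituted succinic anhydride, both C3 epimers)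
Conditions: Ac2O, 50 °C; volatiles removed in vacuo (toluene azeotrope)
Reagents that add atoms: none
Why: Cyclodehydration of a succinic acid through its mixed acetic anhydride closes the five-membered cyclic anhydride by intramolecular acyl substitution under conditions that spare the silyl ether and the trisubstituted alkene.

Step 7
Reactants: 9 3-[(1R)-1-[(tert-butyldimethylsilyl)oxy]-4-methylpent-3-en-1-yl]oxolane-2,5-dione
Product: 10 3-[(1R)-1-[(tert-butyldimethylsilyl)oxy]-4-methylpent-3-en-1-yl]-2,5-bis(trimethylsilyloxy)furan
Conditions: TMSOTf (2.3 equiv), Et3N (3 equiv), CH2Cl2, 0 °C → rt; concentrate, pentane, filter under argon; used crude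
Reagents that add atoms: trimethylsilyl trifluoromethanesulfonate, C[Si](C)(C)OS(=O)(=O)C(F)(F)F
Why: Twofold soft enolization (carbonyl O-silylation by the silyl triflate, then deprotonation by the amine) turns the enolizable anhydride into the aromatic 2,5-bis(silyloxy)furan, a known reaction of succinic anhydrides; no free enolate is formed, so the β-silyloxy group should not be eliminated, and the carbinol center keeps its C–O bond while the ring carbon next to it becomes sp2.

Step 8
Reactants: 10 3-[(1R)-1-[(tert-butyldimethylsilyl)oxy]-4-methylpent-3-en-1-yl]-2,5-bis(trimethylsilyloxy)furan; 11 1,4-benzoquinone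
Product: 14 shikonin, via oxa-bridged cycloadduct 12 (not isolated), via shikonin tert-butyldimethylsilyl ether 13 (not isolated)
Conditions: 11 (3 equiv), CH2Cl2, −78 °C → rt; then HF·pyridine, THF, 0 °C → rt
Reagents that add atoms: none
Why: Diels–Alder reaction of the electron-rich, s-cis-locked furan (diene termini C2 and C5, the former anhydride carbonyl carbons) with one C=C bond of p-benzoquinone forms C1–C8a and C4–C4a in a single suprafacial [4+2] cycloaddition that closes the six-membered carbocycle C1–C4/C4a/C8a. The ketal-type oxygen bridge of 12 then opens by β-elimination, the bridge oxygen is lost, and the resulting ene-tetraone enolizes to the naphthazarin, so no oxidation and no deprotection of the nucleus is needed. The closest known reaction type is the cycloaddition of 2,5-bis(trimethylsilyloxy)furans with quinone, alkene and alkyne dienophiles, which gives p-dioxygenated arenes. No new stereocenter survives, because the bridgehead and ring-fusion centers of 12 (endo/exo and facial mixtures) are all erased on aromatization and the (R) carbinol center is a spectator whose C–O bond is never broken. The step needs concerted cycloaddition to win over Mukaiyama–Michael attack through furan C4 and mono- over bis-annulation, which the cyclic diene with donors at both termini, the absence of Lewis acid and the excess of quinone at low temperature should secure; regiochemistry is moot because the quinone is symmetric. HF·pyridine finally removes all silyl groups without ionizing the carbinol next to the electron-poor ring.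

Step 9
Reactants: 14 shikonin; 15 3-methylbut-2-enoic acid
Product: 16 (1R)-1-(5,8-dihydroxy-1,4-dioxo-1,4-dihydronaphthalen-2-yl)-4-methylpent-3-en-1-yl 3-methylbut-2-enoate (β,β-dimethylacrylshikonin, target)
Conditions: 15, DCC, DMAP (cat.), CH2Cl2, 0 °C → rt
Reagents that add atoms: none
Why: Steglich esterification acylates the secondary side-chain hydroxyl selectively because the two peri hydroxyls are deactivated by hydrogen bonds to the quinone carbonyls; reaction occurs at oxygen under nearly neutral conditions, so the (R) configuration is retained and the senecioyl double bond stays conjugated.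

Compound list
1 | ethyl (3S)-4-bromo-3-hydroxybutanoate | CCOC(=O)C[C@H](O)CBr | starting material
2 | ethyl 2-[(2S)-oxiran-2-yl]acetate | CCOC(=O)C[C@H]1CO1 | intermediate
3 | (2-methylprop-1-en-1-yl)magnesium bromide | CC(C)=C[Mg]Br | starting material
4 | ethyl (3R)-3-hydroxy-6-methylhept-5-enoate | CC(C)=CC[C@@H](O)CC(=O)OCC | intermediate
5 | ethyl (3R)-3-[(tert-butyldimethylsilyl)oxy]-6-methylhept-5-enoate | CC(C)=CC[C@@H](O[Si](C)(C)C(C)(C)C)CC(=O)OCC | intermediate
6 | ethyl bromoacetate | CCOC(=O)CBr | starting material
7 | diethyl 2-[(1R)-1-[(tert-butyldimethylsilyl)oxy]-4-methylpent-3-en-1-yl]butanedioate, both C2 epimers | CC(C)=CC[C@@H](O[Si](C)(C)C(C)(C)C)C(CC(=O)OCC)C(=O)OCC | intermediate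
8 | 2-[(1R)-1-[(tert-butyldimethylsilyl)oxy]-4-methylpent-3-en-1-yl]butanedioic acid, both C2 epimers | CC(C)=CC[C@@H](O[Si](C)(C)C(C)(C)C)C(CC(=O)O)C(=O)O | intermediate
9 | 3-[(1R)-1-[(tert-butyldimethylsilyl)oxy]-4-methylpent-3-en-1-yl]oxolane-2,5-dione, both C3 epimers | CC(C)=CC[C@@H](O[Si](C)(C)C(C)(C)C)C1CC(=O)OC1=O | intermediate
10 | 3-[(1R)-1-[(tert-butyldimethylsilyl)oxy]-4-methylpent-3-en-1-yl]-2,5-bis(trimethylsilyloxy)furan | CC(C)=CC[C@@H](O[Si](C)(C)C(C)(C)C)c1cc(O[Si](C)(C)C)oc1O[Si](C)(C)C | intermediate
11 | 1,4-benzoquinone | O=C1C=CC(=O)C=C1 | starting material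
12 | 2-[(1R)-1-[(tert-butyldimethylsilyl)oxy]-4-methylpent-3-en-1-yl]-1,4-epoxy-1,4-bis(trimethylsilyloxy)-1,4,4a,8a-tetrahydronaphthalene-5,8-dione, mixture of diastereomers at the four new ring centers | CC(C)=CC[C@@H](O[Si](C)(C)C(C)(C)C)C1=CC2(O[Si](C)(C)C)OC1(O[Si](C)(C)C)C1C2C(=O)C=CC1=O | intermediate
13 | 2-[(1R)-1-[(tert-butyldimethylsilyl)oxy]-4-methylpent-3-en-1-yl]-5,8-dihydroxynaphthalene-1,4-dione | CC(C)=CC[C@@H](O[Si](C)(C)C(C)(C)C)C1=CC(=O)c2c(O)ccc(O)c2C1=O | intermediate
14 | shikonin, 5,8-dihydroxy-2-[(1R)-1-hydroxy-4-methylpent-3-en-1-yl]naphthalene-1,4-dione | CC(C)=CC[C@@H](O)C1=CC(=O)c2c(O)ccc(O)c2C1=O | intermediate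
15 | 3-methylbut-2-enoic acid | CC(C)=CC(=O)O | starting material
16 | (1R)-1-(5,8-dihydroxy-1,4-dioxo-1,4-dihydronaphthalen-2-yl)-4-methylpent-3-en-1-yl 3-methylbut-2-enoate | CC(C)=CC[C@@H](OC(=O)C=C(C)C)C1=CC(=O)c2c(O)ccc(O)c2C1=O | target

Total step count: 9. Longest linear sequence: 9 steps (1 → 16).

Steps most likely to fail

Step 8 (key step). The electron-rich furan may add to the quinone through C4 in a Mukaiyama–Michael sense, or be oxidized by it through electron transfer, instead of undergoing cycloaddition; the first-formed naphthazarin may also be annulated a second time. The fallback sets out from 10 and keeps the same two-bond cycloaddition, but replaces the quinone by an aryne, which is neither an oxidant nor a Michael acceptor. 2-Bromo-1,4-bis(methoxymethoxy)benzene F1 (from commercial 2-bromobenzene-1,4-diol, chloromethyl methyl ether and iPr2NEt) is deprotonated with lithium 2,2,6,6-tetramethylpiperidide in THF at −78 °C in the presence of 10. Loss of lithium bromide gives 3,6-bis(methoxymethoxy)benzyne, which the furan traps as the bridged 1,4-epoxy-1,4-bis(trimethylsilyloxy)-1,4-dihydronaphthalene F2 (not isolated). On aqueous work-up this should collapse directly to 2-[(1R)-1-[(tert-butyldimethylsilyl)oxy]-4-methylpent-3-en-1-yl]-5,8-bis(methoxymethoxy)naphthalene-1,4-dione F3, already at the quinone oxidation level. Dilute HCl in methanol (0 °C to rt) then cleaves both methoxymethyl ethers and the silyl ether, and the route is rejoined at 14.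

Step 4. The lithium enolate may expel the β-silyloxy group (E1cB) or be quenched by proton transfer from the bromoacetate before C-alkylation. The fallback sets out from 4 and alkylates before silylation. The Fráter–Seebach dianion of the free β-hydroxy ester (LDA 2.2 equiv, THF, −50 → −20 °C), whose alkoxide cannot leave, is alkylated with tert-butyl bromoacetate. This should give the anti product 4-tert-butyl 1-ethyl (2R)-2-[(1R)-1-hydroxy-4-methylpent-3-en-1-yl]butanedioate F4, whose tert-butyl ester resists lactonization. TBSOTf/2,6-lutidine at −78 °C gives the silyl ether F5. TMSOTf/2,6-lutidine then converts the tert-butyl ester into the trimethylsilyl ester F6 (not isolated), and aqueous LiOH hydrolyses the silyl and ethyl esters. The route is rejoined at 8, here as its single (2R) epimer.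

Step 2. The hindered 2-methylprop-1-enyl copper reagent may open the epoxide too slowly, so that deprotonation next to the ester with ring opening to ethyl 4-hydroxybut-2-enoate, or attack on the ester, takes over. The fallback sets out from 2 and delivers the alkene in two stages. The small, fast vinylmagnesium bromide (CuI cat., THF, −40 °C) opens the epoxide to ethyl (3R)-3-hydroxyhex-5-enoate F7. Cross-metathesis with 2-methylbut-2-ene (second-generation Grubbs catalyst, (H2IMes)(PCy3)Cl2Ru=CHPh, neat alkene, rt → 40 °C) then builds the trisubstituted alkene, and the route is rejoined at 4.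

Further compounds
F1 | step 8 | 2-bromo-1,4-bis(methoxymethoxy)benzene | COCOc1ccc(OCOC)c(Br)c1
F2 | step 8 | 2-[(1R)-1-[(tert-butyldimethylsilyl)oxy]-4-methylpent-3-en-1-yl]-1,4-epoxy-5,8-bis(methoxymethoxy)-1,4-bis(trimethylsilyloxy)-1,4-dihydronaphthalene, mixture of bridge diastereomers | CC(C)=CC[C@@H](O[Si](C)(C)C(C)(C)C)C1=CC2(O[Si](C)(C)C)OC1(O[Si](C)(C)C)c1c(OCOC)ccc(OCOC)c12
F3 | step 8 | 2-[(1R)-1-[(tert-butyldimethylsilyl)oxy]-4-methylpent-3-en-1-yl]-5,8-bis(methoxymethoxy)naphthalene-1,4-dione | CC(C)=CC[C@@H](O[Si](C)(C)C(C)(C)C)C1=CC(=O)c2c(OCOC)ccc(OCOC)c2C1=O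
F4 | step 4 | 4-tert-butyl 1-ethyl (2R)-2-[(1R)-1-hydroxy-4-methylpent-3-en-1-yl]butanedioate | CC(C)=CC[C@@H](O)[C@@H](CC(=O)OC(C)(C)C)C(=O)OCC
F5 | step 4 | 4-tert-butyl 1-ethyl (2R)-2-[(1R)-1-[(tert-butyldimethylsilyl)oxy]-4-methylpent-3-en-1-yl]butanedioate | CC(C)=CC[C@@H](O[Si](C)(C)C(C)(C)C)[C@@H](CC(=O)OC(C)(C)C)C(=O)OCC
F6 | step 4 | 1-ethyl 4-trimethylsilyl (2R)-2-[(1R)-1-[(tert-butyldimethylsilyl)oxy]-4-methylpent-3-en-1-yl]butanedioate | CC(C)=CC[C@@H](O[Si](C)(C)C(C)(C)C)[C@@H](CC(=O)O[Si](C)(C)C)C(=O)OCC
F7 | step 2 | ethyl (3R)-3-hydroxyhex-5-enoate | C=CC[C@@H](O)CC(=O)OCC
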